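## Analysis of the target

Atoms are numbered along the chain: C1 is the lactone carbonyl, C2=C3 the conjugated alkene, C4 the ring CH2, C5 the lactone carbinol, C6 the free carbinol, C7–C10 the tetrahydrofuran carbons (ring oxygen O7), C11 the acylated carbinol and C12 the methyl group.

- The target 19 is a C12 chain folded into a 5,6-dihydro-2H-pyran-2-one (O, C1–C5) and a 2,5-disubstituted tetrahydrofuran (O7, C7–C10). The two rings are joined through C6, and C11 carries a (Z)-4-methoxycinnamate.
- There are five stereocentres: C5 R, C6 S, C7 R, C10 S and C11 S. C5/C6 are anti, C6/C7 are syn, the substituents at C7 and C10 are cis on the ring, and C10/C11 are syn (threo).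
- The conjugated lactone does not tolerate base: it can hydrolyse, or lose a proton at C4 and open to a dienoate. It also accepts nucleophiles at C3, including O7 or O6 of its own side chain.
- The Z-cinnamate can isomerise to the E ester under light or by reversible conjugate addition of nucleophilic catalysts.
- O6 and O11 are both secondary hydroxyls, and only O11 is acylated in the target.
- The difficulty is that all five stereocentres sit on a flexible, oxygen-rich chain, and that three different alkenes (C2=C3, the cinnamate alkene and a precursor alkene at C10=C11) have to be made or kept in each other's presence.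
- The strategy rests on one feature. O7–C10 and C11–O lie on the same side of the C10–C11 bond, and O6/O7 form a syn vicinal pair four atoms away from C10. This is the pattern left by a syn oxidative cyclisation of a C6,C7-diol onto an E C10=C11 alkene. The C6/C7 pair also has the configuration of C2/C3 of D-arabinose 1.

## Retrosynthetic reasoning

**Ester bond O11–acyl (19 to 15 and 18).** The Z-cinnamate is the most fragile group, so it is attached last. Cutting the acyl–oxygen bond gives the diol 15 and the acid 18 and makes the route convergent. The forward esterification has to pick O11 over O6 and must not isomerise the Z alkene. O11 is flanked by a methyl group, while O6 sits between two ring carbons, so a mild carbodiimide coupling at low temperature should favour O11.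

**Cinnamate alkene (18 to 17 to 16).** The Z alkene is cut back to the aldehyde 16. A Z-selective phosphonate olefination followed by ester hydrolysis in the dark supplies 18 in two steps.

**O7–C10 and C11–O (15 to 14).** Both bonds are cut in one retrosynthetic step. This removes the tetrahydrofuran and the stereocentres C10 and C11 and leads to the dihydroxy alkene 14. In the forward direction the C6,C7-diol binds hexavalent osmium, and the metal delivers O7 and an oxo oxygen to one face of the E alkene. The cut is made here because the ring and two stereocentres are gained from an acyclic precursor, and because the ring geometry (cis) and the C10/C11 relationship (threo) are fixed by the mechanism and not by a reagent choice.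

**Silyl ethers and lactone ring (14 to 13 to 12 to 11).** The diol of 14 is carried as two silyl ethers (13) and is freed under acidic fluoride conditions. The lactone is cut at C2=C3 (ring-closing metathesis of the acrylate 12) and at the O5–acyl bond (acylation of the homoallylic alcohol 11). The lactone is built late for two reasons. It would not survive the basic cross-coupling that builds the side chain. And the allyl group of 11 would compete in a hydroboration if it were present earlier.

**C4–C5 (11 to 10).** Cutting the allyl group from C5 gives the aldehyde 10. The forward reaction must set C5 as R, that is anti to O6. The polar Felkin–Anh preference of the α-silyloxy aldehyde points this way. The syn arrangement of the two silyloxy groups makes substrate control alone unreliable, so a chiral allylboron reagent whose own facial preference matches the substrate bias is used.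

**C9–C10 (10 to 9 to 6 and 7).** The aldehyde is traced back to the alcohol 9. The C9–C10 bond is cut to the terminal alkene 6 and the alkenyl bromide 7, which corresponds to a hydroboration and B-alkyl Suzuki coupling. The E geometry of C10=C11 comes from 7 with retention. This matters because the alkene geometry becomes the C11 configuration in the key step. The coupling is run at the alcohol oxidation level, since an aldehyde would be reduced by the borane.

**Sugar fragmentation (6 to 5 to 4).** The pent-4-enyl unit of 6 with its two carbinols comes from the 5-iodofuranoside 4 by zinc-mediated reductive fragmentation. This releases the C8=C9 vinyl group and the C5 aldehyde (5) together. The aldehyde is reduced in the same flask, so that the side chain can be built first while C5 is parked as a primary alcohol.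

**Furanoside preparation (4 to 3 to 2 to 1).** Silylation, selective iodination of the primary hydroxyl and kinetic methyl glycosidation lead back to D-arabinose 1. Its C2 and C3 become C6 and C7, and its C4 stereocentre is removed in the fragmentation.

## Alternatives that were turned down

**Alternative 1:** The tetrahydrofuran is cut at C7–C8. The precursor is the cis enol acetal A2, a 4-methylidene-1,3-dioxolane made from a dioxolanone of a D-threonine (A3)-derived dihydroxy acid and a C3–C7 aldehyde.
- Forward key step: Me2AlCl ionises A2 at the acetal carbon C7, and the enolate carbon C8 of the resulting ion pair recombines with C7 (a Petasis–Ferrier-type rearrangement). This gives the 2,5-cis tetrahydrofuran-3-one A1.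
- For it: C10 and C11 come from the amino acid pool, the cis ring follows from the tethered recombination, and O11 (4-methoxybenzyl ether) is distinguished from O6 (silyl ether) from the start. On this last point it is stronger than the chosen route, which has to rely on a steric preference in the final acylation.
- Against it: A1 carries a carbonyl at C9 that the target does not have, and its removal costs two or three steps in the presence of a terminal alkene. The required 10S,11S configuration corresponds to the unnatural enantiomer A3. O5 and O6 carry the same silyl group in A1, so the lactone annulation needs a selective deprotection. The C5/C6 stereo problem is only moved into the aldehyde partner.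
- Comparison: the chosen route forms the ring, C10 and C11 in one step from a precursor with no superfluous oxidation, and should be six to eight steps shorter. What it offers in place of the built-in O6/O11 differentiation is a short end game with one selective acylation and a protecting-group fallback.

**Alternative 2:** C6–C7 and C10–C11 are cut together. The precursors are furan A5 and 1,1,3,3-tetrabromoacetone A6.
- Forward key step: zinc reduction of A6 gives a three-carbon cation that adds across the 2- and 5-positions of A5 in a [4+3] cycloaddition. Zn/Cu debromination then gives the meso bicyclic ketone A4, whose carbonyl carbon is the future C5.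
- For it: the starting materials are very cheap, and the oxygen bridge fixes the cis relationship of C7 and C10 with complete certainty. On that point it is at least as strong as the chosen route. O11 would later come from a Baeyer–Villiger insertion between C5 and C11 and would then be distinct from O6, which is also an advantage.
- Against it: A4 is meso and has no substituent at C6 or C11. The route needs an enantioselective desymmetrisation, hydrogenation of C8=C9, an α-hydroxylation at C6 and an α-methylation at C11 with the correct facial sense, and a regioselective Baeyer–Villiger oxidation. After that, C5 arrives at the acid oxidation level and still needs reduction and a stereoselective allylation, the same problem the chosen route has.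
- Comparison: the sequence would be well beyond eighteen steps, with every stereocentre except the ring pair set by separate substrate-controlled reactions. The chosen route takes C6 and C7 from 1 and sets C10 and C11 in one step.

**Alternative 3:** The lactone is cut at O–C1 and C1–C2. The precursor is the vinyl epoxide A8, which already contains the tetrahydrofuran.
- Forward key step: Fe2(CO)9 opens A8 at the allylic carbon C4. After carbon monoxide insertion at iron, the acyl carbon couples with the allyl terminus C2 under carbon monoxide pressure and closes the 3,6-dihydro-2H-pyran-2-one A7.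
- For it: the C5–O bond is never broken, so C5 is taken over from the epoxide. C1 comes from carbon monoxide. No metathesis catalyst meets a second alkene, which is an advantage over step 9 of the chosen route.
- Against it: the step needs stoichiometric iron carbonyl and high pressure on an advanced intermediate. The coupling can also occur at C4 and give a four-membered lactone. A7 is the β,γ-unsaturated isomer, and moving the alkene into conjugation needs base, which the lactone tolerates worst. This strategy also says nothing about the tetrahydrofuran, which would still need its own solution, and A8 requires a separate stereoselective epoxide synthesis.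
- Comparison: the chosen route makes the conjugated lactone directly in three routine steps (allylboration, acryloylation, metathesis) and spends its risk on the step that builds the ring and two stereocentres.

Key step: step 11

## Route

Remark: compounds 2–4 are used as anomeric mixtures, because C1 becomes the aldehyde carbon in step 4. Catalyst-bound turnover species are described in the Why lines and carry no numbers. TBS stands for tert-butyldimethylsilyl.

Step 1
Reactants: 1 D-arabinose
Product: 2 methyl D-arabinofuranoside (α/β mixture at C1)
Conditions: AcCl (0.1 equiv), MeOH, rt, short reaction time; NaHCO3 quench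
Reagents that add atoms: methanol, CO
Why: Kinetic Fischer glycosidation stops at the five-membered glycosides before they equilibrate to pyranosides; the three carbinol centres are not touched.

Step 2
Reactants: 2 methyl D-arabinofuranoside
Product: 3 methyl 5-deoxy-5-iodo-D-arabinofuranoside
Conditions: I2, PPh3, imidazole, THF, 60 °C
Reagents that add atoms: iodine, II
Why: Appel-type iodination (Garegg–Samuelsson conditions) is selective for the only primary hydroxyl, because the bulky alkoxyphosphonium salt forms and is displaced fastest at C5.

Step 3
Reactants: 3 methyl 5-deoxy-5-iodo-D-arabinofuranoside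
Product: 4 methyl 2,3-bis-O-TBS-5-deoxy-5-iodo-D-arabinofuranoside
Conditions: TBSOTf (2.4 equiv), 2,6-lutidine, CH2Cl2, 0 °C to rt
Reagents that add atoms: tert-butyldimethylsilyl trifluoromethanesulfonate, CC(C)(C)[Si](C)(C)OS(=O)(=O)C(F)(F)F
Why: Silyl triflate silylation covers both secondary hydroxyls of the trans diol; silyl ethers are chosen because they do not chelate in the later allylation and can be removed by acidic fluoride next to the lactone.

Step 4
Reactants: 4 methyl 2,3-bis-O-TBS-5-deoxy-5-iodo-D-arabinofuranoside
Product: 6 (2R,3R)-2,3-bis(TBS-oxy)pent-4-en-1-ol, via pentenal 5 (not isolated)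
Conditions: Zn dust (activated), THF–H2O (4:1), ultrasound, 40 °C; then NaBH4, 0 °C
Reagents that add atoms: none
Why: Bernet–Vasella reductive fragmentation: zinc inserts into the C–I bond and the organozinc expels the ring oxygen, so the vinyl group and the aldehyde 5 (after loss of methanol from the hemiacetal) form together; immediate NaBH4 reduction parks the epimerisable α-silyloxy aldehyde as the alcohol with both carbinol centres intact.

Step 5
Reactants: 6 (2R,3R)-2,3-bis(TBS-oxy)pent-4-en-1-ol; 7 (E)-1-bromoprop-1-ene
Product: 9 (2R,3R,6E)-2,3-bis(TBS-oxy)oct-6-en-1-ol, via alkylborane 8 (not isolated)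
Conditions: 9-BBN (2.5 equiv), THF, rt to 45 °C; then 7 (3 equiv), PdCl2(dppf) (5 mol%), AsPh3, K3PO4 (aq), DMF, rt
Reagents that add atoms: none
Why: Anti-Markovnikov hydroboration of the only terminal alkene followed by B-alkyl Suzuki–Miyaura coupling, which keeps the E geometry of the alkenyl bromide; the free hydroxyl travels as its borinate and is released on aqueous work-up.

Step 6
Reactants: 9 (2R,3R,6E)-2,3-bis(TBS-oxy)oct-6-en-1-ol
Product: 10 (2S,3R,6E)-2,3-bis(TBS-oxy)oct-6-enal
Conditions: Dess–Martin periodinane, NaHCO3, CH2Cl2, 0 °C to rt
Reagents that add atoms: none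
Why: Buffered Dess–Martin oxidation stops at the aldehyde and should not epimerise the α-silyloxy centre; the crude aldehyde is used at once.

Step 7
Reactants: 10 (2S,3R,6E)-2,3-bis(TBS-oxy)oct-6-enal
Product: 11 (4R,5R,6R,9E)-5,6-bis(TBS-oxy)undeca-1,9-dien-4-ol
Conditions: allyl-B(Ipc)2 derived from (−)-α-pinene (1.5 equiv), Et2O, −78 °C; then NaOH, H2O2, 0 °C to rt
Reagents that add atoms: B-allylbis(isopinocampheyl)borane from (−)-α-pinene, C=CCB([C@H]1C[C@H]2C[C@@H]([C@@H]1C)C2(C)C)[C@H]1C[C@H]2C[C@@H]([C@@H]1C)C2(C)C
Why: Brown allylboration through a closed chair transition state; this antipode of the reagent delivers the allyl group to the Re face of the aldehyde, the face also favoured by polar Felkin–Anh control from the C6 silyloxy group, so reagent and substrate reinforce each other and set C5 as R, anti to O6.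

Step 8
Reactants: 11 (4R,5R,6R,9E)-5,6-bis(TBS-oxy)undeca-1,9-dien-4-ol
Product: 12 (4R,5R,6R,9E)-5,6-bis(TBS-oxy)undeca-1,9-dien-4-yl prop-2-enoate
Conditions: acryloyl chloride, iPr2NEt, DMAP (cat.), CH2Cl2, −20 to 0 °C
Reagents that add atoms: acryloyl chloride, C=CC(=O)Cl
Why: Acylation of the only free hydroxyl with an acid chloride under amine base; the low temperature suppresses polymerisation and conjugate addition to the acrylate.

Step 9
Reactants: 12 (4R,5R,6R,9E)-5,6-bis(TBS-oxy)undeca-1,9-dien-4-yl prop-2-enoate
Product: 13 (6R)-6-[(1R,2R,5E)-1,2-bis(TBS-oxy)hept-5-en-1-yl]-5,6-dihydro-2H-pyran-2-one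
Conditions: second-generation Grubbs catalyst RuCl2(=CHPh)(PCy3)(H2IMes) (5 mol%), CH2Cl2 (5 mM), 40 °C
Reagents that add atoms: none
Why: Ring-closing metathesis: the ruthenium carbene loads on the terminal allyl alkene and closes the six-membered ring onto the acrylate with loss of ethene; the internal E alkene is a slower partner, could only close an eight-membered ring, and is protected from cross-metathesis by high dilution.

Step 10
Reactants: 13 (6R)-6-[(1R,2R,5E)-1,2-bis(TBS-oxy)hept-5-en-1-yl]-5,6-dihydro-2H-pyran-2-one
Product: 14 (6R)-6-[(1S,2R,5E)-1,2-dihydroxyhept-5-en-1-yl]-5,6-dihydro-2H-pyran-2-one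
Conditions: HF·pyridine, pyridine, THF, 0 °C to rt
Reagents that add atoms: none
Why: Fluoride-mediated desilylation under mildly acidic conditions frees the syn diol without the base that would open the lactone or trigger conjugate addition of O7 to C3; the diol is used promptly.

Step 11
Reactants: 14 (6R)-6-[(1S,2R,5E)-1,2-dihydroxyhept-5-en-1-yl]-5,6-dihydro-2H-pyran-2-one
Product: 15 (6R)-6-{(S)-hydroxy[(2R,5S)-5-[(1S)-1-hydroxyethyl]oxolan-2-yl]methyl}-5,6-dihydro-2H-pyran-2-one
Conditions: K2OsO4·2H2O (5 mol%), pyridine N-oxide (2 equiv), citric acid, Cu(OTf)2, MeCN–H2O, 60 °C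
Reagents that add atoms: pyridine N-oxide, [O-][n+]1ccccc1
Why: The syn C6,C7-diol condenses with hexavalent osmium to a dioxo-osmium glycolate, and the Os–O7 bond together with one oxo ligand adds across C10=C11 in a concerted [3+2] manner, which forms O7–C10 and C11–O in one event and leaves tetravalent osmium that pyridine N-oxide returns to the hexavalent state before hydrolysis releases 15. The closest known reaction type is the osmium-catalysed oxidative cyclisation of 1,2-diols that carry an alkene four atoms from the proximal hydroxyl, which gives 2,5-cis-tetrahydrofurans. The tetrahydrofuran closes in the 5-exo mode, O7 onto C10 with C11 outside the ring. C10 is controlled by C7: the two-carbon tether lets the alkene reach the O7–Os=O unit only in the arrangement that places H7 and H10 on the same side, so the ring must be cis and C10 becomes S. C11 is controlled by the alkene geometry, because both oxygens are delivered from osmium to the same face of the E alkene, which gives the threo pair and therefore 11S. The step needs chemoselectivity for C10=C11 over the lactone alkene C2=C3; this is secured because the oxidant is held on the diol and reaches only the tethered alkene, because the conjugated alkene is electron-poor, and because pyridine N-oxide should not take osmium to the octavalent state, so no free OsO4 is available for intermolecular dihydroxylation. The acidic medium speeds up ligand exchange at osmium and avoids the base that would open the lactone.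

Step 12
Reactants: 16 4-methoxybenzaldehyde
Product: 17 methyl (2Z)-3-(4-methoxyphenyl)prop-2-enoate
Conditions: (CF3CH2O)2P(O)CH2CO2Me, KN(SiMe3)2, 18-crown-6, THF, −78 °C
Reagents that add atoms: methyl 2-[bis(2,2,2-trifluoroethoxy)phosphoryl]acetate, COC(=O)CP(=O)(OCC(F)(F)F)OCC(F)(F)F
Why: Still–Gennari olefination: the electron-poor phosphonate and the dissociated potassium counter-ion make elimination of the first-formed adduct fast, which gives the Z enoate under kinetic control.

Step 13
Reactants: 17 methyl (2Z)-3-(4-methoxyphenyl)prop-2-enoate
Product: 18 (2Z)-3-(4-methoxyphenyl)prop-2-enoic acid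
Conditions: LiOH, THF–H2O, rt, dark; then aq. HCl to pH 3
Reagents that add atoms: lithium hydroxide, [Li+].[OH-]
Why: Ester saponification by acyl–oxygen cleavage does not touch the alkene; exclusion of light keeps the Z geometry.

Step 14
Reactants: 15 (6R)-6-{(S)-hydroxy[(2R,5S)-5-[(1S)-1-hydroxyethyl]oxolan-2-yl]methyl}-5,6-dihydro-2H-pyran-2-one; 18 (2Z)-3-(4-methoxyphenyl)prop-2-enoic acid
Product: 19 (1S)-1-[(2S,5R)-5-{(S)-hydroxy[(2R)-6-oxo-3,6-dihydro-2H-pyran-2-yl]methyl}oxolan-2-yl]ethyl (2Z)-3-(4-methoxyphenyl)prop-2-enoate
Conditions: DCC (1.1 equiv), DMAP (0.1 equiv), CH2Cl2, −20 to 0 °C, dark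
Reagents that add atoms: none
Why: Steglich esterification; O11 is flanked by a methyl group while O6 lies between two ring carbons, so the acyl transfer should occur at O11, and the low temperature, the small amount of DMAP and the electron-rich aryl group limit Z-to-E isomerisation.

## Compound list

1 | D-arabinose | O=C[C@@H](O)[C@H](O)[C@H](O)CO | starting material
2 | methyl D-arabinofuranoside (α/β mixture) | COC1O[C@H](CO)[C@@H](O)[C@@H]1O | intermediate
3 | methyl 5-deoxy-5-iodo-D-arabinofuranoside | COC1O[C@H](CI)[C@@H](O)[C@@H]1O | intermediate
4 | methyl 2,3-bis-O-(tert-butyldimethylsilyl)-5-deoxy-5-iodo-D-arabinofuranoside | COC1O[C@H](CI)[C@@H](O[Si](C)(C)C(C)(C)C)[C@@H]1O[Si](C)(C)C(C)(C)C | intermediate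
5 | (2S,3R)-2,3-bis[(tert-butyldimethylsilyl)oxy]pent-4-enal | O=C[C@@H](O[Si](C)(C)C(C)(C)C)[C@H](O[Si](C)(C)C(C)(C)C)C=C | intermediate
6 | (2R,3R)-2,3-bis[(tert-butyldimethylsilyl)oxy]pent-4-en-1-ol | OC[C@@H](O[Si](C)(C)C(C)(C)C)[C@H](O[Si](C)(C)C(C)(C)C)C=C | intermediate
7 | (E)-1-bromoprop-1-ene | C/C=C/Br | starting material
8 | 9-[(3R,4R)-3,4-bis[(tert-butyldimethylsilyl)oxy]-5-(9-borabicyclo[3.3.1]nonan-9-yloxy)pentyl]-9-borabicyclo[3.3.1]nonane | C1CCC2CCCC1B2CC[C@@H](O[Si](C)(C)C(C)(C)C)[C@H](O[Si](C)(C)C(C)(C)C)COB1C2CCCC1CCC2 | intermediate
9 | (2R,3R,6E)-2,3-bis[(tert-butyldimethylsilyl)oxy]oct-6-en-1-ol | OC[C@@H](O[Si](C)(C)C(C)(C)C)[C@H](O[Si](C)(C)C(C)(C)C)CC/C=C/C | intermediate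
10 | (2S,3R,6E)-2,3-bis[(tert-butyldimethylsilyl)oxy]oct-6-enal | O=C[C@@H](O[Si](C)(C)C(C)(C)C)[C@H](O[Si](C)(C)C(C)(C)C)CC/C=C/C | intermediate
11 | (4R,5R,6R,9E)-5,6-bis[(tert-butyldimethylsilyl)oxy]undeca-1,9-dien-4-ol | C=CC[C@@H](O)[C@@H](O[Si](C)(C)C(C)(C)C)[C@H](O[Si](C)(C)C(C)(C)C)CC/C=C/C | intermediate
12 | (4R,5R,6R,9E)-5,6-bis[(tert-butyldimethylsilyl)oxy]undeca-1,9-dien-4-yl prop-2-enoate | C=CC[C@@H](OC(=O)C=C)[C@@H](O[Si](C)(C)C(C)(C)C)[C@H](O[Si](C)(C)C(C)(C)C)CC/C=C/C | intermediate
13 | (6R)-6-[(1R,2R,5E)-1,2-bis[(tert-butyldimethylsilyl)oxy]hept-5-en-1-yl]-5,6-dihydro-2H-pyran-2-one | C/C=C/CC[C@@H](O[Si](C)(C)C(C)(C)C)[C@H](O[Si](C)(C)C(C)(C)C)[C@H]1CC=CC(=O)O1 | intermediate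
14 | (6R)-6-[(1S,2R,5E)-1,2-dihydroxyhept-5-en-1-yl]-5,6-dihydro-2H-pyran-2-one | C/C=C/CC[C@@H](O)[C@H](O)[C@H]1CC=CC(=O)O1 | intermediate
15 | (6R)-6-{(S)-hydroxy[(2R,5S)-5-[(1S)-1-hydroxyethyl]oxolan-2-yl]methyl}-5,6-dihydro-2H-pyran-2-one | O[C@@H](C)[C@@H]1CC[C@H]([C@H](O)[C@H]2CC=CC(=O)O2)O1 | intermediate
16 | 4-methoxybenzaldehyde | COc1ccc(C=O)cc1 | starting material
17 | methyl (2Z)-3-(4-methoxyphenyl)prop-2-enoate | COC(=O)/C=C\c1ccc(OC)cc1 | intermediate
18 | (2Z)-3-(4-methoxyphenyl)prop-2-enoic acid | OC(=O)/C=C\c1ccc(OC)cc1 | intermediate
19 | (1S)-1-[(2S,5R)-5-{(S)-hydroxy[(2R)-6-oxo-3,6-dihydro-2H-pyran-2-yl]methyl}oxolan-2-yl]ethyl (2Z)-3-(4-methoxyphenyl)prop-2-enoate | COc1ccc(/C=C\C(=O)O[C@@H](C)[C@@H]2CC[C@H]([C@H](O)[C@H]3CC=CC(=O)O3)O2)cc1 | target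

## Step count and least certain steps

Total step count: 14. Longest linear sequence: 12 steps (steps 1–11 and 14, from 1); steps 12 and 13 form the two-step side branch to 18.

**Step 11 (key step).**
- Most likely failure: osmium is diverted to intermolecular dihydroxylation of C2=C3, or to dihydroxylation of C10=C11 without ring closure. A second risk is Lewis-acid-promoted conjugate addition of O7 to C3 before the osmate ester has formed. Both follow from the conjugated lactone being present during an oxidation that needs a free diol.
- Fallback: it sets out from 13 and returns at 19, using anti addition across C10=C11 and a later inversion at C11 in place of the syn addition.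
  - Shi epoxidation of 13 (D-fructose-derived ketone catalyst, 2KHSO5·KHSO4·K2SO4, K2CO3 buffer, MeCN–dimethoxymethane–H2O, 0 °C) should give the (10R,11R)-epoxide F1.
  - HF·pyridine buffered with pyridine, then catalytic camphorsulfonic acid, frees the diol and lets O7 open the epoxide at C10 in the 5-exo mode with inversion. This should give the C11 epimer of 15, the 11R-alcohol F2, with the cis ring.
  - Mitsunobu esterification of F2 with 18 (PPh3, diisopropyl azodicarboxylate) inverts C11 and should give 19 directly, replacing steps 10, 11 and 14.

**Step 14.**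
- Most likely failure: insufficient discrimination between O11 and O6, with O6-acylated and bis-acylated material formed, because both are secondary hydroxyls and differ only in their neighbours. Erosion of the Z geometry by the nucleophilic catalyst is a second hazard.
- Fallback: it sets out from 15 and returns at 19, turning the kinetic acylation into a protecting-group sequence.
  - Silylation of both hydroxyls (Et3SiOTf, 2,6-lutidine) gives the bis(triethylsilyl) ether F3.
  - Mild acid methanolysis (pyridinium p-toluenesulfonate, MeOH–CH2Cl2, 0 °C) removes the less hindered silyl group at O11 and gives the O6-silyl alcohol F4.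
  - Esterification of F4 with 18 (DCC, catalytic DMAP) gives the silylated ester F5, and HF·pyridine releases 19.

**Step 7.**
- Most likely failure: poor facial selectivity at the aldehyde, since the syn arrangement of the two silyloxy groups gives a weaker intrinsic bias than an anti arrangement would. Partial epimerisation of the α-silyloxy aldehyde before addition is also possible.
- Fallback: it sets out from 10 and returns at 12, making both epimers usable. The C5 epimer, the 4S-alcohol F6, is separated and esterified with acrylic acid under Mitsunobu conditions (PPh3, diisopropyl azodicarboxylate). This inverts C5 and gives 12, while the 4R-alcohol 11 goes through step 8 as planned.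

**Step 9.**
- Most likely failure: the ruthenium carbene engages the internal C10=C11 alkene, with loss of the propenyl end or scrambling of the E geometry, or closure onto the hindered acrylate stalls and dimers form.
- Fallback: it sets out from 10 and returns at 13, building the lactone without metathesis.
  - Propargylation of 10 (allenyl-B(pin) with a chiral phosphoric acid catalyst, or Zn-mediated Barbier addition of propargyl bromide under Felkin control) gives the homopropargylic alcohol F7.
  - Double deprotonation (n-BuLi, 2.2 equiv) and carboxylation with CO2 gives the hydroxy ynoic acid F8.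
  - Semihydrogenation (H2, Pd/CaCO3 poisoned with Pb(OAc)2, quinoline) gives the Z hydroxy acid, which lactonises to 13 with a trace of acid.

**Step 5.**
- Most likely failure: slow hydroboration of a vinyl group that is flanked by a silyloxy-bearing carbon, followed by protodeboronation or β-hydride elimination during a slow transmetalation while the volatile bromide 7 is lost.
- Fallback: it sets out from 6 and returns at 9, using a substitution at C9 in place of the cross-coupling.
  - Pivaloylation of 6 gives the pivalate F9.
  - Hydroboration–oxidation with a less hindered borane (BH3·SMe2, then NaBO3) gives the primary alcohol F10.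
  - I2, PPh3 and imidazole give the iodide F11.
  - Displacement with ((E)-MeCH=CH)2CuLi (from 7, t-BuLi and CuI) gives the coupled pivalate F12, and iBu2AlH removes the pivalate to give 9.

## Further compounds

F1 | step 11 | (6R)-6-[(1R,2R)-1,2-bis[(tert-butyldimethylsilyl)oxy]-4-[(2R,3R)-3-methyloxiran-2-yl]butyl]-5,6-dihydro-2H-pyran-2-one | C[C@H]1O[C@@H]1CC[C@@H](O[Si](C)(C)C(C)(C)C)[C@H](O[Si](C)(C)C(C)(C)C)[C@H]2CC=CC(=O)O2
F2 | step 11 | (6R)-6-{(S)-hydroxy[(2R,5S)-5-[(1R)-1-hydroxyethyl]oxolan-2-yl]methyl}-5,6-dihydro-2H-pyran-2-one | O[C@H](C)[C@@H]1CC[C@H]([C@H](O)[C@H]2CC=CC(=O)O2)O1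
F3 | step 14 | (6R)-6-{(S)-[(2R,5S)-5-[(1S)-1-(triethylsilyloxy)ethyl]oxolan-2-yl](triethylsilyloxy)methyl}-5,6-dihydro-2H-pyran-2-one | CC[Si](CC)(CC)O[C@@H](C)[C@@H]1CC[C@H]([C@H](O[Si](CC)(CC)CC)[C@H]2CC=CC(=O)O2)O1
F4 | step 14 | (6R)-6-{(S)-[(2R,5S)-5-[(1S)-1-hydroxyethyl]oxolan-2-yl](triethylsilyloxy)methyl}-5,6-dihydro-2H-pyran-2-one | O[C@@H](C)[C@@H]1CC[C@H]([C@H](O[Si](CC)(CC)CC)[C@H]2CC=CC(=O)O2)O1
F5 | step 14 | (1S)-1-[(2S,5R)-5-{(S)-[(2R)-6-oxo-3,6-dihydro-2H-pyran-2-yl](triethylsilyloxy)methyl}oxolan-2-yl]ethyl (2Z)-3-(4-methoxyphenyl)prop-2-enoate | COc1ccc(/C=C\C(=O)O[C@@H](C)[C@@H]2CC[C@H]([C@H](O[Si](CC)(CC)CC)[C@H]3CC=CC(=O)O3)O2)cc1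
F6 | step 7 | (4S,5R,6R,9E)-5,6-bis[(tert-butyldimethylsilyl)oxy]undeca-1,9-dien-4-ol | C=CC[C@H](O)[C@@H](O[Si](C)(C)C(C)(C)C)[C@H](O[Si](C)(C)C(C)(C)C)CC/C=C/C
F7 | step 9 | (4R,5R,6R,9E)-5,6-bis[(tert-butyldimethylsilyl)oxy]undec-9-en-1-yn-4-ol | C#CC[C@@H](O)[C@@H](O[Si](C)(C)C(C)(C)C)[C@H](O[Si](C)(C)C(C)(C)C)CC/C=C/C
F8 | step 9 | (5R,6R,7R,10E)-6,7-bis[(tert-butyldimethylsilyl)oxy]-5-hydroxydodec-10-en-2-ynoic acid | OC(=O)C#CC[C@@H](O)[C@@H](O[Si](C)(C)C(C)(C)C)[C@H](O[Si](C)(C)C(C)(C)C)CC/C=C/C
F9 | step 5 | (2R,3R)-2,3-bis[(tert-butyldimethylsilyl)oxy]pent-4-en-1-yl 2,2-dimethylpropanoate | CC(C)(C)C(=O)OC[C@@H](O[Si](C)(C)C(C)(C)C)[C@H](O[Si](C)(C)C(C)(C)C)C=C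
F10 | step 5 | (2R,3R)-2,3-bis[(tert-butyldimethylsilyl)oxy]-5-hydroxypentyl 2,2-dimethylpropanoate | CC(C)(C)C(=O)OC[C@@H](O[Si](C)(C)C(C)(C)C)[C@H](O[Si](C)(C)C(C)(C)C)CCO
F11 | step 5 | (2R,3R)-2,3-bis[(tert-butyldimethylsilyl)oxy]-5-iodopentyl 2,2-dimethylpropanoate | CC(C)(C)C(=O)OC[C@@H](O[Si](C)(C)C(C)(C)C)[C@H](O[Si](C)(C)C(C)(C)C)CCI
F12 | step 5 | (2R,3R,6E)-2,3-bis[(tert-butyldimethylsilyl)oxy]oct-6-en-1-yl 2,2-dimethylpropanoate | CC(C)(C)C(=O)OC[C@@H](O[Si](C)(C)C(C)(C)C)[C@H](O[Si](C)(C)C(C)(C)C)CC/C=C/C
A1 | alternative 1 | 2,5-cis tetrahydrofuran-3-one carrying C3–C12 (4-methoxybenzyl ether at O11, silyl ethers at O5 and O6) | COc1ccc(CO[C@@H](C)[C@H]2O[C@@H]([C@H](O[Si](C)(C)C(C)(C)C)[C@H](O[Si](C)(C)C(C)(C)C)CC=C)CC2=O)cc1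
A2 | alternative 1 | cis-2,5-disubstituted 4-methylidene-1,3-dioxolane (enol acetal precursor of A1) | COc1ccc(CO[C@@H](C)[C@H]2O[C@@H]([C@H](O[Si](C)(C)C(C)(C)C)[C@H](O[Si](C)(C)C(C)(C)C)CC=C)OC2=C)cc1
A3 | alternative 1 | D-threonine | C[C@@H]([C@H](C(=O)O)N)O
A4 | alternative 2 | 8-oxabicyclo[3.2.1]oct-6-en-3-one (meso) | O=C1C[C@@H]2C=C[C@H](C1)O2
A5 | alternative 2 | furan | c1ccoc1
A6 | alternative 2 | 1,1,3,3-tetrabromopropan-2-one | O=C(C(Br)Br)C(Br)Br
A7 | alternative 3 | 6-substituted 3,6-dihydro-2H-pyran-2-one (β,γ-unsaturated lactone, bis-silyl ether) | CC(C)(C)[Si](C)(C)O[C@@H](C)[C@@H]1CC[C@H]([C@H](O[Si](C)(C)C(C)(C)C)[C@H]2C=CCC(=O)O2)O1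
A8 | alternative 3 | trans vinyl epoxide at C4–C5 carrying the silylated tetrahydrofuran side chain | CC(C)(C)[Si](C)(C)O[C@@H](C)[C@@H]1CC[C@H]([C@H](O[Si](C)(C)C(C)(C)C)[C@@H]2O[C@H]2C=C)O1
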